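**Strategy.** The route rests on disconnecting the CH2–CH2 bond of the ethano bridge between ring A (the 3-hydroxy-4-aryloxyphenyl ring) and ring D (the 4-hydroxy-3-aryloxyphenyl ring). Each of these two benzylic carbons is a latent formyl carbon, and the one on ring A is para to the A–O–B ether oxygen, so the same aldehyde first activates an SNAr ether synthesis. The key step, an intramolecular McMurry coupling, joins the two formyl carbons of an acyclic tetra-aryl dialdehyde that already holds both diaryl ethers and the B–C ethano bridge, closing the 20-membered ring as a stilbene; one hydrogenation then saturates it and frees both phenols.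

Key step: step 4

Remark on the chemistry: the target has no stereocentre, and the 20-membered ring is assumed to be conformationally mobile (no stable planar chirality), so the route needs no stereocontrol. Ring B is the meta-linked 3-aryloxyphenyl ring and ring C the para-linked 4-aryloxyphenyl ring; the connections are A–O–B, B–CH2CH2–C, C–O–D and D–CH2CH2–A.

**Step 1**
Reactants: 1 3-iodophenol; 2 3-(benzyloxy)-4-fluorobenzaldehyde
Product: 3 3-(benzyloxy)-4-(3-iodophenoxy)benzaldehyde
Conditions: K2CO3, DMF, 110 °C
Reagents that add atoms: none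
Why: The para-formyl group activates the C–F bond of 2 for nucleophilic aromatic substitution (SNAr) by the phenoxide of 1, while the aryl iodide and the benzyl ether are inert to carbonate in DMF.

**Step 2**
Reactants: 3 3-(benzyloxy)-4-(3-iodophenoxy)benzaldehyde; 4 4-bromostyrene
Product: 6 3-(benzyloxy)-4-{3-[2-(4-bromophenyl)ethyl]phenoxy}benzaldehyde, via B-[2-(4-bromophenyl)ethyl]-9-BBN 5 (not isolated)
Conditions: 4 (1.3 equiv), 9-BBN (1.2 equiv), THF, 0 °C to rt; then 3, PdCl2(dppf) (5 mol %), aq. K3PO4, DMF, rt
Reagents that add atoms: none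
Why: Anti-Markovnikov hydroboration of the styrene followed by B-alkyl Suzuki–Miyaura coupling should install the saturated B–C bridge directly, because oxidative addition at room temperature favours the C–I bond of 3 over the C–Br bond and the aldehyde is safe once no B–H remains (4 in excess over 9-BBN).

**Step 3**
Reactants: 6 3-(benzyloxy)-4-{3-[2-(4-bromophenyl)ethyl]phenoxy}benzaldehyde; 7 4-(benzyloxy)-3-hydroxybenzaldehyde
Product: 8 4-(benzyloxy)-3-[4-(2-{3-[2-(benzyloxy)-4-formylphenoxy]phenyl}ethyl)phenoxy]benzaldehyde
Conditions: CuI (10 mol %), picolinic acid (20 mol %), K3PO4, DMSO, 90 °C, Ar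
Reagents that add atoms: none
Why: Ligand-accelerated Ullmann diaryl ether synthesis should couple the ortho-alkoxyphenol 7 with the unactivated aryl bromide, and non-enolisable aryl aldehydes and benzyl ethers tolerate the phosphate base.

**Step 4**
Reactants: 8 4-(benzyloxy)-3-[4-(2-{3-[2-(benzyloxy)-4-formylphenoxy]phenyl}ethyl)phenoxy]benzaldehyde
Product: 10 macrocyclic stilbene bis(benzyl ether) with a D–CH=CH–A bridge (E/Z mixture expected), via titanium pinacolate 9 (not isolated)
Conditions: TiCl4, Zn, pyridine, THF, reflux; 8 added by syringe pump (final ca. 2 mM)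
Reagents that add atoms: none
Why: Low-valent titanium from TiCl4/Zn transfers single electrons to both formyl groups, the ketyl radicals couple on titanium to the cyclic pinacolate 9 (the ring-closing C–C bond), and deoxygenation at reflux gives the stilbene. The closest known reaction type is the intramolecular McMurry coupling of dialdehydes to cyclophane-type macrocyclic stilbenes. The 20-membered ring is closed by end-to-end reductive carbonyl coupling of the formyl carbons on rings A and D, a macrocyclisation outside Baldwin's classification. No lasting stereocentre is formed: the two carbinol centres of 9 are lost on deoxygenation and the alkene geometry of 10 is erased in step 5. The step needs intramolecular over intermolecular coupling, which pseudo-high dilution, the two bent diaryl ether hinges and the flexible B–C ethano bridge should secure; benzyl and diaryl ethers are inert to the reagent.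

**Step 5**
Reactants: 10 macrocyclic stilbene bis(benzyl ether)
Product: 11 target macrocyclic bis(bibenzyl) diphenol (CNP0329842.0)
Conditions: H2 (1 atm), 10% Pd/C, EtOAc/MeOH, rt
Reagents that add atoms: none
Why: Heterogeneous hydrogenation should saturate the stilbene and hydrogenolyse both benzyl ethers in one operation, the diaryl ethers being stable and no stereocentre being created.

**Compound list**
1 | 3-iodophenol | Oc1cccc(I)c1 | starting material
2 | 3-(benzyloxy)-4-fluorobenzaldehyde | O=Cc1ccc(F)c(OCc2ccccc2)c1 | starting material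
3 | 3-(benzyloxy)-4-(3-iodophenoxy)benzaldehyde | O=Cc1ccc(Oc2cccc(I)c2)c(OCc2ccccc2)c1 | intermediate
4 | 4-bromostyrene | C=Cc1ccc(Br)cc1 | starting material
5 | B-[2-(4-bromophenyl)ethyl]-9-borabicyclo[3.3.1]nonane | Brc1ccc(CCB2C3CCCC2CCC3)cc1 | intermediate
6 | 3-(benzyloxy)-4-{3-[2-(4-bromophenyl)ethyl]phenoxy}benzaldehyde | O=Cc1ccc(Oc2cccc(CCc3ccc(Br)cc3)c2)c(OCc2ccccc2)c1 | intermediate
7 | 4-(benzyloxy)-3-hydroxybenzaldehyde | O=Cc1ccc(OCc2ccccc2)c(O)c1 | starting material
8 | 4-(benzyloxy)-3-[4-(2-{3-[2-(benzyloxy)-4-formylphenoxy]phenyl}ethyl)phenoxy]benzaldehyde | O=Cc1ccc(Oc2cccc(CCc3ccc(Oc4cc(C=O)ccc4OCc4ccccc4)cc3)c2)c(OCc2ccccc2)c1 | intermediate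
9 | macrocyclic titanium pinacolate, drawn as the free 1,2-diol (diastereomer mixture, configuration not defined) | c1ccccc1COc1cc2ccc1Oc1cccc(c1)CCc1ccc(cc1)Oc1cc(ccc1OCc1ccccc1)C(O)C2O | intermediate
10 | macrocyclic stilbene bis(benzyl ether): rings linked A–O–B, B–CH2CH2–C, C–O–D, D–CH=CH–A, OBn on rings A and D ortho to the ether oxygen (E/Z mixture, geometry not defined) | c1ccccc1COc1cc2ccc1Oc1cccc(c1)CCc1ccc(cc1)Oc1cc(ccc1OCc1ccccc1)C=C2 | intermediate
11 | target macrocyclic bis(bibenzyl) diphenol, achiral | Oc1cc2ccc1Oc1cccc(c1)CCc1ccc(cc1)Oc1cc(ccc1O)CC2 | target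

**Total step count:** 5. **Longest linear sequence:** 5 (steps 1–5).

**Steps most likely to fail**

Step 4: intermolecular coupling to oligomers, or arrest at the pinacol stage, may compete with ring closure. The fallback closes the same bond by olefin metathesis. It sets out from 8: double Wittig methylenation (Ph3PCH3Br, KOtBu, THF, 0 °C) should give the bis-styrene 2-(benzyloxy)-1-(3-{2-[4-(2-(benzyloxy)-5-vinylphenoxy)phenyl]ethyl}phenoxy)-4-vinylbenzene F1. Ring-closing metathesis (Grubbs II, toluene, 80 °C, ca. 1 mM) with loss of ethylene should then return to the route at 10.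

Step 2: oxidative addition may also occur at the C–Br bond (oligomers), or residual borane may reduce the aldehyde. The fallback builds the B–C bridge before any aldehyde is present. It sets out from 2 and bypasses 3. Sonogashira coupling of commercial 3-ethynylphenol with 1-bromo-4-iodobenzene (PdCl2(PPh3)2, CuI, Et3N, THF, rt, iodide-selective) should give 3-[(4-bromophenyl)ethynyl]phenol F2. Hydrogenation over diphenyl sulfide-poisoned Pd/C (H2, 1 atm, EtOAc), which spares aryl bromides, should give 3-[2-(4-bromophenyl)ethyl]phenol F3. SNAr of F3 on 2 (K2CO3, DMF, 110 °C) rejoins the route at 6.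

Step 3: the copper-catalysed coupling may stall through slow activation of the electron-neutral bromide, or lose bromine by protodehalogenation. The fallback reverses the polarity of ring C and forms the ether oxidatively at room temperature. It sets out from 6: Miyaura borylation (B2pin2, PdCl2(dppf), KOAc, dioxane, 80 °C) should give the pinacol boronate 3-(benzyloxy)-4-(3-{2-[4-(4,4,5,5-tetramethyl-1,3,2-dioxaborolan-2-yl)phenyl]ethyl}phenoxy)benzaldehyde F4. Cleavage of the pinacol ester (NaIO4, NH4OAc, acetone/H2O) should give the boronic acid (4-{2-[3-(2-(benzyloxy)-4-formylphenoxy)phenyl]ethyl}phenyl)boronic acid F5. Chan–Lam–Evans coupling of F5 with 7 (Cu(OAc)2, pyridine, 4 Å MS, CH2Cl2, air, rt) returns to the route at 8.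

**Further compounds**
F1 | step 4 | 2-(benzyloxy)-1-(3-{2-[4-(2-(benzyloxy)-5-vinylphenoxy)phenyl]ethyl}phenoxy)-4-vinylbenzene | C=Cc1ccc(Oc2cccc(CCc3ccc(Oc4cc(C=C)ccc4OCc4ccccc4)cc3)c2)c(OCc2ccccc2)c1
F2 | step 2 | 3-[(4-bromophenyl)ethynyl]phenol | Oc1cccc(C#Cc2ccc(Br)cc2)c1
F3 | step 2 | 3-[2-(4-bromophenyl)ethyl]phenol | Oc1cccc(CCc2ccc(Br)cc2)c1
F4 | step 3 | 3-(benzyloxy)-4-(3-{2-[4-(4,4,5,5-tetramethyl-1,3,2-dioxaborolan-2-yl)phenyl]ethyl}phenoxy)benzaldehyde | O=Cc1ccc(Oc2cccc(CCc3ccc(B4OC(C)(C)C(C)(C)O4)cc3)c2)c(OCc2ccccc2)c1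
F5 | step 3 | (4-{2-[3-(2-(benzyloxy)-4-formylphenoxy)phenyl]ethyl}phenyl)boronic acid | O=Cc1ccc(Oc2cccc(CCc3ccc(B(O)O)cc3)c2)c(OCc2ccccc2)c1
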